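J, the mono adduct, appears within hours in two earlier runs and then drains away, so the flask's peak should lie where its making stops outrunning its loss.

| setting | north-east | south-east | flask |
|---|---|---|---|
| G | 0.14 M | 0.22 M | 0.10 M |
| D | 3 equiv | 3 equiv | 3.00 equiv |
| remark | run made earlier | run made earlier |  |
| time |  |  | 5.0 d |

| run | time / d | J / % |
|---|---|---|
| north-east | 0.0417 | 95.4 |
| north-east | 0.104 | 96.7 |
| north-east | 0.250 | 93.0 |
| north-east | 0.625 | 84.6 |
| north-east | 1.67 | 60.8 |
| north-east | 4.00 | 18.5 |
| south-east | 0.0417 | 98.3 |
| south-east | 0.104 | 96.7 |
| south-east | 0.250 | 92.7 |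
| south-east | 0.625 | 84.5 |
| south-east | 1.67 | 60.3 |
| south-east | 4.00 | 18.5 |

(readings scatter by 0.3 percentage points)

- the analysis behind the earlier runs scatters by 0.3 percentage points, standard deviation
- a reading or a percentage of J counts all its forms, free or not

* time, not beyond 5.0 d, at which the flask holds most J
* the amount of J, in percent of the G charged, at that time
* earliest time at which at least nineteen twentieths of that best amount are there
* latest time at which they still are, in d

At 0.0417 d the north-east run reads 95.4% and the south-east run 98.3%, yet at 0.104 d both read 96.7%. I therefore take them to share one falling curve and read the early gap of 2.9 percentage points as G still unreacted in the north-east run, neglecting the smaller remainder in the south-east run.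

G is the limiting reagent. Let k be the rate constant of G + D → J and c the starting G. With 3 equiv of D, D levels off near 2c, and the fraction x of G left follows x = (2/3) exp(−2kct). The gap then reads k ≈ 268 M⁻¹ d⁻¹.

From 0.104 d to 0.625 d the north-east run loses 0.232 d⁻¹ of its charge as J, and the south-east run loses about the same. The two read alike at their last reading, 18.5% and 18.5%. G's time scale, 0.0133 d in the north-east run, is far shorter than 4.00 d, so the early gap has closed by then; that says nothing about why the later loss in percent matches at the two concentrations, and I take that match simply as read from the runs.

I assume the same loss in the flask. Making, 2kc·x, meets it at x = 0.432%: this crossing remainder, the G left when making J falls to the rate of loss, is reached at 0.0938 d. Running the shared curve back to that time and subtracting the remainder, I get 96.5% J.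

The forecast says 0.095 d (0.075 d to 0.125 d), 96.7%, 1.1 h and 0.3 d, holding that “The peak comes where formation equals loss”.

The flask peaks at 0.0924 d with 96.7%, and the window runs from 1.05 h to 0.303 d.

    D + J → L (k = 1.86 × 10⁻⁴ M⁻¹ s⁻¹)
    Q ⇌ J, rate k2*(cs2 - [J]) while solid is left; crystals form when [J] > cs2 (solubility = 8.10 mM, k = 0.0195 s⁻¹)
    G + D → J (k = 0.00311 M⁻¹ s⁻¹)

At 0.0924 d the flask holds 0.484% G against my 0.432%, while crystals Q, counted in J, make up 88.6% of the charge. A neighbour flask charged with 0.025 M of G reckons to a remainder of 1.73%, reached at 0.272 d with 91.1% J, and its simulated best is 90.7%. At 5.00 d that neighbour holds 13.2% J and 86.8% L.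

The data are calculated from invented constants.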